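**Plan**
- Retrosynthesis: the 7‑O‑methyl bond is cut first, then O1–C8a and C4–C4a together. This frees the whole A ring as an aryne and leaves an enolate–ester O1–C2–C3(aryl)–C4 as its partner.
- Enabling feature: C4a and C8a are adjacent A‑ring carbons that bear the C4 carbonyl and O1. That is the pattern left when an aryne takes an oxygen nucleophile at one carbon and an acyl group at the other. The 6,7‑dioxygenation lets the aryne be symmetric.
- Forward: aldehyde 1 → phenol → bromophenol → silylaryl triflate 7 (A ring). Acid 8 → ester → formylated enol ester 12 (B ring plus C2–C3–C4). 7 and 12 close the pyranone, the only ring formed. Debenzylation and 7‑O‑methylation finish the route.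
- Stereochemistry: the target has no stereocentre. The only geometric element, the Z enol(ate) of 12, is held by chelation.

Key step: step 6

Assumption: the target is achiral, so "single enantiomer" imposes no requirement; enol 12 is drawn as its hydrogen‑bonded Z tautomer although it equilibrates with the aldehyde form.

**Route**

Step 1
Reactants: 1 3,4-bis(benzyloxy)benzaldehyde
Product: 3 3,4-bis(benzyloxy)phenol, via aryl formate 2 (not isolated)
Conditions: mCPBA, CH2Cl2, 0 °C → rt; aq. NaHCO3 wash; K2CO3 (cat.), MeOH, rt
Reagents that add atoms: mCPBA (3-chloroperoxybenzoic acid), O=C(OO)c1cccc(Cl)c1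
Why: Dakin-type Baeyer–Villiger oxidation, in which the electron-rich dialkoxyaryl group migrates in preference to hydrogen to give the aryl formate, which mild methanolysis should cleave while the benzyl ethers stay untouched.

Step 2
Reactants: 3 3,4-bis(benzyloxy)phenol
Product: 4 4,5-bis(benzyloxy)-2-bromophenol
Conditions: NBS (1.0 equiv), CH2Cl2, −40 °C → 0 °C
Reagents that add atoms: N-bromosuccinimide, O=C1CCC(=O)N1Br
Why: Electrophilic aromatic bromination should go to the position ortho to the hydroxyl and para to the 3-benzyloxy group, which is the most activated and least hindered site, the other ortho position being wedged between two oxygens.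

Step 3
Reactants: 4 4,5-bis(benzyloxy)-2-bromophenol
Product: 7 4,5-bis(benzyloxy)-2-(trimethylsilyl)phenyl trifluoromethanesulfonate, via aryl trimethylsilyl ether 5 (not isolated), via lithium 2-silylphenoxide 6 (not isolated)
Conditions: HMDS, THF, 70 °C, then evaporation; n-BuLi, THF, −78 °C; Tf2O, −78 °C → rt
Reagents that add atoms: hexamethyldisilazane, C[Si](C)(C)N[Si](C)(C)C; trifluoromethanesulfonic anhydride, O=S(=O)(OS(=O)(=O)C(F)(F)F)C(F)(F)F
Why: O-silylation, bromine–lithium exchange (faster at −78 °C than benzylic deprotonation) and an anionic 1,3 O→C silyl shift (retro-Brook rearrangement) should give the ortho-silyl phenoxide, which is trapped as the triflate, the standard access to ortho-silylaryl triflate aryne precursors.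

Step 4
Reactants: 8 (2,4,5-trimethoxyphenyl)acetic acid
Product: 9 methyl (2,4,5-trimethoxyphenyl)acetate
Conditions: MeOH, H2SO4 (cat.), reflux
Reagents that add atoms: methanol, CO
Why: Fischer esterification in excess methanol, to which the aryl methyl ethers are inert.

Step 5
Reactants: 9 methyl (2,4,5-trimethoxyphenyl)acetate; 10 methyl formate
Product: 12 methyl (Z)-3-hydroxy-2-(2,4,5-trimethoxyphenyl)acrylate, via sodium enolate 11 (not isolated)
Conditions: NaH (1.5 equiv), HCO2Me (excess), THF, 0 °C → rt; then 1 M HCl
Reagents that add atoms: none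
Why: Crossed Claisen condensation (C-formylation) of the arylacetate enolate with non-enolisable methyl formate, driven by formation of the stabilised enolate 11, should give after acidification the enol ester, whose Z form is fixed by the O–H···O=C hydrogen bond.

Step 6
Reactants: 7 4,5-bis(benzyloxy)-2-(trimethylsilyl)phenyl trifluoromethanesulfonate; 12 methyl (Z)-3-hydroxy-2-(2,4,5-trimethoxyphenyl)acrylate
Product: 15 6,7-bis(benzyloxy)-3-(2,4,5-trimethoxyphenyl)-4H-chromen-4-one, via caesium enolate 13 (not isolated), via 4,5-bis(benzyloxy)benzyne 14 (not isolated)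
Conditions: 7 (1.5 equiv), CsF (4 equiv), THF, 65 °C
Reagents that add atoms: none
Why: Proposed new method: fluoride deprotonates enol 12 to the caesium enolate 13 and, by attack at silicon with loss of triflate, releases the symmetric aryne 14; the formyl-derived enolate oxygen adds to the aryne (O1–C8a) and the aryl anion generated next to the new C–O bond attacks the ester carbonyl and expels methoxide (C4–C4a). The closest known reaction type is the fluoride-mediated annulation of arynes with methyl salicylates to xanthones (O-arylation, then intramolecular acyl substitution), with a vinylogous carboxylate oxygen here in place of the phenoxide. The pyranone, the only ring formed, closes by 6-exo-trig attack of the aryl carbanion on the ester C=O, and no stereocentre is created. The step needs O- rather than C-arylation of the ambident enolate: C3 of the future chromone is already fully substituted and flanked by the twisted 2-methoxyaryl ring and the ester, so C-attack would have to build a congested quaternary carbon, while the loosely paired caesium enolate in THF exposes oxygen. It also needs the U-shaped Z enolate, which caesium chelation between the enolate and ester oxygens should maintain, so that the aryl anion forms beside the ester and cyclises faster than it is protonated. No regiochemical choice arises on the A ring because the two aryne carbons are equivalent.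

Step 7
Reactants: 15 6,7-bis(benzyloxy)-3-(2,4,5-trimethoxyphenyl)-4H-chromen-4-one
Product: 16 6,7-dihydroxy-3-(2,4,5-trimethoxyphenyl)-4H-chromen-4-one
Conditions: H2 (1 atm), 10% Pd/C, THF–MeOH, rt, stopped at complete debenzylation
Reagents that add atoms: none
Why: Catalytic hydrogenolysis of benzyl aryl ethers should be much faster than reduction of the conjugated C2=C3 bond and leaves the four methyl ethers intact.

Step 8
Reactants: 16 6,7-dihydroxy-3-(2,4,5-trimethoxyphenyl)-4H-chromen-4-one
Product: 17 6-hydroxy-7-methoxy-3-(2,4,5-trimethoxyphenyl)-4H-chromen-4-one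
Conditions: MeI (1.1 equiv), KHCO3 (1.2 equiv), DMF, 40 °C
Reagents that add atoms: iodomethane, CI
Why: Regioselective Williamson O-methylation: the 7-hydroxyl is para to C4a and conjugated with the C4 carbonyl (a vinylogous acid, clearly more acidic than the 6-hydroxyl), so one equivalent of a weak base should ionise and methylate only O7.

**Compound list**

1 | 3,4-bis(benzyloxy)benzaldehyde | O=Cc1ccc(OCc2ccccc2)c(OCc2ccccc2)c1 | starting material
2 | 3,4-bis(benzyloxy)phenyl formate (formed in situ) | O=COc1ccc(OCc2ccccc2)c(OCc2ccccc2)c1 | intermediate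
3 | 3,4-bis(benzyloxy)phenol | Oc1ccc(OCc2ccccc2)c(OCc2ccccc2)c1 | intermediate
4 | 4,5-bis(benzyloxy)-2-bromophenol | Oc1cc(OCc2ccccc2)c(OCc2ccccc2)cc1Br | intermediate
5 | [4,5-bis(benzyloxy)-2-bromophenoxy]trimethylsilane (formed in situ) | C[Si](C)(C)Oc1cc(OCc2ccccc2)c(OCc2ccccc2)cc1Br | intermediate
6 | lithium 4,5-bis(benzyloxy)-2-(trimethylsilyl)phenoxide (formed in situ) | [Li+].[O-]c1cc(OCc2ccccc2)c(OCc2ccccc2)cc1[Si](C)(C)C | intermediate
7 | 4,5-bis(benzyloxy)-2-(trimethylsilyl)phenyl trifluoromethanesulfonate | C[Si](C)(C)c1cc(OCc2ccccc2)c(OCc2ccccc2)cc1OS(=O)(=O)C(F)(F)F | intermediate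
8 | (2,4,5-trimethoxyphenyl)acetic acid | OC(=O)Cc1cc(OC)c(OC)cc1OC | starting material
9 | methyl (2,4,5-trimethoxyphenyl)acetate | COC(=O)Cc1cc(OC)c(OC)cc1OC | intermediate
10 | methyl formate | COC=O | starting material
11 | sodium (Z)-3-methoxy-3-oxo-2-(2,4,5-trimethoxyphenyl)prop-1-en-1-olate (formed in situ) | [Na+].[O-]/C=C(/c1cc(OC)c(OC)cc1OC)C(=O)OC | intermediate
12 | methyl (Z)-3-hydroxy-2-(2,4,5-trimethoxyphenyl)acrylate | O/C=C(/c1cc(OC)c(OC)cc1OC)C(=O)OC | intermediate
13 | caesium (Z)-3-methoxy-3-oxo-2-(2,4,5-trimethoxyphenyl)prop-1-en-1-olate (formed in situ) | [Cs+].[O-]/C=C(/c1cc(OC)c(OC)cc1OC)C(=O)OC | intermediate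
14 | 4,5-bis(benzyloxy)benzyne (formed in situ) | C1(OCc2ccccc2)=CC#CC=C1OCc3ccccc3 | intermediate
15 | 6,7-bis(benzyloxy)-3-(2,4,5-trimethoxyphenyl)-4H-chromen-4-one | O=c1c(-c2cc(OC)c(OC)cc2OC)coc2cc(OCc3ccccc3)c(OCc3ccccc3)cc12 | intermediate
16 | 6,7-dihydroxy-3-(2,4,5-trimethoxyphenyl)-4H-chromen-4-one | O=c1c(-c2cc(OC)c(OC)cc2OC)coc2cc(O)c(O)cc12 | intermediate
17 | 6-hydroxy-7-methoxy-3-(2,4,5-trimethoxyphenyl)-4H-chromen-4-one | COc1cc2occ(-c3cc(OC)c(OC)cc3OC)c(=O)c2cc1O | target

**Step count**

Total: 8 steps. Longest linear sequence: 6 steps (1 → 3 → 4 → 7 → 15 → 16 → 17).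

**Steps most likely to fail**

1. Step 6. Three processes could prevent ring closure. The ambident enolate could be arylated at carbon, after which the formyl group would shift to the aryl anion (net aryne insertion into the C–CHO bond). The aryl anion could be protonated before it reaches the ester. The oxygen could be arylated from the E enolate geometry, which cannot cyclise.
Fallback with known chemistry: it sets out from triflate 7 and acid 8 (taken before esterification). The established fluoride-mediated C–O addition of carboxylic acids to arynes (CsF, THF, 125 °C, sealed tube) involves carboxylate O-arylation followed by a 1,3 O→C acyl shift. It should give 1-[4,5-bis(benzyloxy)-2-hydroxyphenyl]-2-(2,4,5-trimethoxyphenyl)ethan-1-one F1. Heating this deoxybenzoin with N,N-dimethylformamide dimethyl acetal in toluene should give (E)-1-[4,5-bis(benzyloxy)-2-hydroxyphenyl]-3-(dimethylamino)-2-(2,4,5-trimethoxyphenyl)prop-2-en-1-one F2. This enaminone closes onto the phenol with loss of dimethylamine, and the route is rejoined at 15.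

2. Step 8. Discrimination between the two phenols may be incomplete, so that methylation also occurs at O6 or at both oxygens.
Fallback: it sets out from diol 16. Acetylation (Ac2O, pyridine) should give 4-oxo-3-(2,4,5-trimethoxyphenyl)-4H-chromene-6,7-diyl diacetate F3. Thiophenol with imidazole in NMP at 0 °C removes the more electrophilic 7-O-acetyl group, the ester of the more acidic phenol, to give 7-hydroxy-4-oxo-3-(2,4,5-trimethoxyphenyl)-4H-chromen-6-yl acetate F4. Neutral Mitsunobu methylation (MeOH, PPh3, DIAD, THF) should then give 7-methoxy-4-oxo-3-(2,4,5-trimethoxyphenyl)-4H-chromen-6-yl acetate F5. Methanolysis (K2CO3, MeOH) returns to the route at 17.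

3. Step 7. The C2=C3 bond of the chromone may be saturated in competition with hydrogenolysis, or debenzylation may stall at a mono-benzyl ether.
Fallback: it sets out from 15. Non-reductive Lewis-acid debenzylation with BCl3 and pentamethylbenzene as benzyl-cation scavenger (CH2Cl2, −78 °C) spares methyl ethers and the enone. It returns to the route at 16 without passing through any new compound (F0).

**Further compounds**

F1 | step 6 | 1-[4,5-bis(benzyloxy)-2-hydroxyphenyl]-2-(2,4,5-trimethoxyphenyl)ethan-1-one | O=C(Cc1cc(OC)c(OC)cc1OC)c1cc(OCc2ccccc2)c(OCc2ccccc2)cc1O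
F2 | step 6 | (E)-1-[4,5-bis(benzyloxy)-2-hydroxyphenyl]-3-(dimethylamino)-2-(2,4,5-trimethoxyphenyl)prop-2-en-1-one | CN(C)/C=C(\c1cc(OC)c(OC)cc1OC)C(=O)c1cc(OCc2ccccc2)c(OCc2ccccc2)cc1O
F3 | step 8 | 4-oxo-3-(2,4,5-trimethoxyphenyl)-4H-chromene-6,7-diyl diacetate | O=c1c(-c2cc(OC)c(OC)cc2OC)coc2cc(OC(C)=O)c(OC(C)=O)cc12
F4 | step 8 | 7-hydroxy-4-oxo-3-(2,4,5-trimethoxyphenyl)-4H-chromen-6-yl acetate | O=c1c(-c2cc(OC)c(OC)cc2OC)coc2cc(O)c(OC(C)=O)cc12
F5 | step 8 | 7-methoxy-4-oxo-3-(2,4,5-trimethoxyphenyl)-4H-chromen-6-yl acetate | O=c1c(-c2cc(OC)c(OC)cc2OC)coc2cc(OC)c(OC(C)=O)cc12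
F0 | step 7 | none | none
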